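## Analysis of the target

- The target (32) is a tetralin. Aromatic ring A carries hydroxyls on C5 and C6 and the carboxyl on C7, leaving only C8–H; saturated ring B carries a methyl on C4 and the side chain on C1 (tetralin numbered C1–C8 from the side-chain carbon).
- The side chain is C11(C20H2OH)–C12–C13–C14–C15(CH3)–C16H2OH.
- There are four stereocentres. C1 (S) and C4 (R) are both benzylic and trans across ring B. C11 (S) is vicinal to C1. C15 (S) lies three methylenes beyond C11, so no neighbouring centre can steer it.
- Sensitive groups are the catechol (air oxidation, kept as methyl ethers to the last step), the salicylic-type acid, the two primary alcohols, and the benzylic methines C1 and C4, which must never sit α to a carbonyl.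
- The hard parts are the remote 1,5-pair C11/C15 and the attachment of C11 next to C1 with defined configuration.
- The strategy rests on one feature: C11 and C15 each bear a hydroxymethyl carbon (C20, C16) and are bridged by C12–C14. Joining C16 to C20 as a double bond turns C11–C12–C13–C14–C15–C16=C20 into a cycloheptene with the tetralin and the methyl cis on the two allylic carbons. The remote relationship becomes a ring cis relationship.

## Retrosynthetic reasoning

**32 ⇒ 31.** The two O–CH3 bonds at C5 and C6 are cut last. The methyl ethers protect the catechol through every oxidative step and direct the metalation that places the carboxyl.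

**31 ⇒ 29.** C16 and C20 are reconnected as the alkene of a cycloheptene. In the forward sense one oxidative cleavage with reductive work-up releases both hydroxymethyl groups, and the cis ring relationship becomes (11S,15S).

**29 ⇒ 27.** The C7–carboxyl bond is cut. C7 is the only ring position ortho to a methoxy group, so directed lithiation of 27 can go nowhere else on ring A. Doing this before the alkene is cleaved means no hydroxyl protection is needed, and the acid deactivates the arene toward the later oxidant.

**27 ⇒ 25 ⇒ 24 ⇒ 23.** An ester is placed on C14 and a C13=C14 alkene is introduced; this is the retron of a vinylcarbene annulation. Forward, the ester is excised (conjugate reduction, saponification, radical decarboxylation) while C16 and C20 are still tied up as an alkene. If the diol were released first, the C16 hydroxyl would lactonise onto the C14 ester and the C20 hydroxyl could add to the enoate.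

**23 ⇒ 17 + 21.** C14–C15 and C11–C12 are cut, giving the (E,E)-diene 17 and the vinyldiazoacetate 21. No other cut of the seven-membered ring keeps the C16=C20 alkene and supplies C12–C14 as one three-carbon piece. Forward, cyclopropanation and Cope rearrangement must set C15 and C11 together.

**21 ⇒ 20 ⇒ 19 ⇒ 18.** The diazo ester goes back to methyl acetoacetate 18 by dehydration, ketone reduction and diazo transfer.

**17 ⇒ 15 + 16, and 15 ⇒ 13 + 14.** The diene is cut at C15=C16 (olefination of enal 15 with sulfone 16) and the enal at C20 (cross-metathesis of vinyl compound 13 with crotonaldehyde 14). Building the diene outward from a vinyl group keeps C1 away from any α-carbonyl position.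

**13 ⇒ 9 + 10, and 9 ⇒ 8.** The C1–C11 bond is cut to boronic ester 9 and vinyl Grignard 10; a 1,2-metallate shift transfers C1 with retention. The C1–B bond comes from a catalyst-controlled Markovnikov hydroboration of the styrene-type alkene of 8.

**8 ⇒ 6 ⇒ 4 + 5, then 4 ⇒ 3 ⇒ 1 + 2.** Ring B is opened at C1–C8a: an oxocarbenium ion from enol ether 6 attacks the arene para to a methoxy group and then loses methanol. 6 is the one-carbon homologue of aldehyde 4 (Wittig with 5). The C4–aryl bond and the C4 stereocentre come from asymmetric conjugate addition of boronic acid 1 to crotonate 2.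

## Alternatives that were turned down

**Alternative 1: pyrone–alkyne cycloaddition.**
- Disconnection: C7–C8 and C4a–C8a, so ring A itself is traced to a 2-pyrone whose C3–C6 become C7, C6, C5 and C4a.
- Forward key step: heating the pyrone–alkyne A2 makes the tethered terminal alkyne add across pyrone C3/C6; loss of CO2 gives the tetralin ester A1.
- For: the substitution pattern of ring A, carboxyl included, is fixed by construction, and two rings form in one irreversible step. On arene regiochemistry it is stronger than the chosen route, which needs a late metalation.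
- Against: the step creates no stereocentre. All four (C1, C4, C11, C15) must already sit on the open chain of A2, including the contiguous C1/C11 pair and the remote C15. C4 is attached to pyrone C6, where its hydrogen is vinylogously acidic. An unactivated alkyne needs high temperature.
- Comparison: the chosen route creates and correlates C11 and C15 in its key step and starts from a simple arene; A2 needs a long linear chain synthesis first.

**Alternative 2: carboalumination and cross-coupling.**
- Disconnection: C13–C14 and C15–CH3.
- Forward key step: zirconium-catalysed enantioselective methylalumination of allyl alcohol A5 gives a chiral alkylalane, which is coupled in the same flask under palladium catalysis with alkenyl iodide A4 to give A3.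
- For: it is convergent, sets C15 by reagent control exactly where needed, and carries no sacrificial carbon. On convergence and atom economy it is stronger than the chosen route.
- Against: methylalumination of A5 is only moderately selective, and 1,5-related diastereomers of A3 would be hard to separate. A4 must already contain the C1/C11 pair, which the key step does not help to build. Alkene saturation and debenzylation follow.
- Comparison: the chosen route ties C11 to C15 through one transition state instead of two independent inductions, and makes C11 in the same operation.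

**Alternative 3: arene opening of a lactone-fused cyclopropane.**
- Disconnection: C1–C8a, ring B closed by the arene.
- Forward key step: a Lewis acid activates the doubly acceptor-substituted cyclopropane A7; C8a attacks C1 opposite the departing C12 and gives lactone A6 with inversion at C1.
- For: C1 is set stereospecifically as ring B closes, and the C1/C11 relationship comes from one cyclopropane. On that relationship it is stronger than the chosen route, which sets C1 and C11 in separate catalyst-controlled steps.
- Against: C1 of A7 bears only an alkyl group, so opening needs forcing acid and may proceed through an open cation or elimination, losing the inversion. A6 still lacks C14–C16 and the C15 stereocentre, carries an extra ester, and has a lactone carbonyl at C13 that must end as CH2.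
- Comparison: the chosen route solves the remote centre inside its key step and needs fewer operations afterwards.

Key step: step 12

Remark: the sense of induction of (S)-BINAP (step 1) and (S)-DTBM-SEGPHOS (step 5) is assigned by analogy with the closest simple substrates; the mirror-image ligand is available in each case. Both enantiomers of Rh2(DOSP)4 (step 12) are available, and the one that gives 23 is chosen by trial.

In step names, Tet = (1S,4R)-5,6-dimethoxy-4-methyl-1,2,3,4-tetrahydronaphthalen-1-yl; full names are in the compound list.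

## Route

Step 1
Reactants: 1 2,3-dimethoxyphenylboronic acid; 2 methyl (E)-but-2-enoate
Product: 3 methyl (3R)-3-(2,3-dimethoxyphenyl)butanoate
Conditions: [Rh(acac)(C2H4)2] (3 mol%), (S)-BINAP, dioxane/H2O 10:1, 100 °C
Reagents that add atoms: none
Why: Hayashi–Miyaura rhodium-catalysed asymmetric 1,4-addition; the aryl–rhodium species inserts the enoate on the face set by the BINAP chelate, which should give the 3R ester (C4 of the target); a bulkier crotonate ester is the obvious lever if higher enantiopurity is wanted.

Step 2
Reactants: 3 methyl (3R)-3-(2,3-dimethoxyphenyl)butanoate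
Product: 4 (3R)-3-(2,3-dimethoxyphenyl)butanal
Conditions: i-Bu2AlH (1.05 equiv), CH2Cl2, −78 °C; aq. potassium sodium tartrate
Reagents that add atoms: none
Why: Partial reduction of an ester through the tetrahedral aluminium hemiacetal, which survives at −78 °C; the stereocentre is β to the carbonyl and not at risk.

Step 3
Reactants: 4 (3R)-3-(2,3-dimethoxyphenyl)butanal; 5 (methoxymethyl)triphenylphosphonium chloride
Product: 6 1,2-dimethoxy-3-[(2R)-5-methoxypent-4-en-2-yl]benzene (E/Z mixture)
Conditions: 5, KN(SiMe3)2, THF, 0 °C; then 4, 0 °C → rt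
Reagents that add atoms: none
Why: Wittig methoxymethylenation adds the carbon that becomes C1; the alkene geometry is irrelevant because both isomers give the same oxocarbenium ion.

Step 4
Reactants: 6 1,2-dimethoxy-3-[(2R)-5-methoxypent-4-en-2-yl]benzene
Product: 8 (1R)-7,8-dimethoxy-1-methyl-1,2-dihydronaphthalene, via 1-methoxytetralin 7 (not isolated)
Conditions: p-TsOH·H2O (10 mol%), benzene (0.02 M), 70 °C
Reagents that add atoms: none
Why: Acid-mediated intramolecular Friedel–Crafts cyclisation of an enol ether (Bradsher-type cyclodehydration): the oxocarbenium ion is attacked by the ring carbon para to a methoxy group, closing the six-membered ring, and the p-methoxybenzylic ether 7 then loses methanol to the styrene; C4 is not involved.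

Step 5
Reactants: 8 (1R)-7,8-dimethoxy-1-methyl-1,2-dihydronaphthalene
Product: 9 2-[(1R,4R)-5,6-dimethoxy-4-methyl-1,2,3,4-tetrahydronaphthalen-1-yl]-4,4,5,5-tetramethyl-1,3,2-dioxaborolane
Conditions: CuCl (5 mol%), (S)-DTBM-SEGPHOS (5.5 mol%), NaOt-Bu (10 mol%), pinacolborane, toluene, rt
Reagents that add atoms: pinacolborane, CC1(C)OBOC1(C)C
Why: Copper-hydride hydroboration: Markovnikov hydrocupration puts copper on benzylic C1, and σ-bond metathesis with the borane gives the boronic ester with retention. The bisphosphine selects the alkene face, and attack anti to the pseudoaxial C4 methyl points the same way, so ligand and substrate should cooperate to give the trans (1R,4R) isomer.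

Step 6
Reactants: 9 boronic ester; 10 ethenylmagnesium bromide
Product: 13 (1S,4R)-1-ethenyl-5,6-dimethoxy-4-methyl-1,2,3,4-tetrahydronaphthalene, via vinylboronate complex 11 (not isolated), via β-iodoalkylboronic ester 12 (not isolated)
Conditions: 10 (4 equiv), THF/DMSO 1:1, 0 °C → rt; I2, MeOH, 0 °C; NaOMe, MeOH, 0 °C → rt
Reagents that add atoms: none
Why: Zweifel olefination: iodination of the vinyl group of 11 triggers a 1,2-shift of the tetralinyl group from boron to carbon with retention at C1 (12), and methoxide induces anti elimination of boron and iodine; the C1 configuration is carried unchanged into 13.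

Step 7
Reactants: 13 Tet-CH=CH2; 14 (E)-but-2-enal
Product: 15 (2E)-3-Tet-prop-2-enal
Conditions: 14 (6 equiv), second-generation Hoveyda–Grubbs catalyst (5 mol%), CH2Cl2, 40 °C
Reagents that add atoms: none
Why: Olefin cross-metathesis of a terminal alkene with an enal, releasing propene; E selectivity is thermodynamic, and C1 is γ to the carbonyl and cannot epimerise by simple enolisation.

Step 8
Reactants: 15 (2E)-3-Tet-prop-2-enal; 16 5-(ethanesulfonyl)-1-phenyl-1H-tetrazole
Product: 17 (1S,4R)-5,6-dimethoxy-4-methyl-1-[(1E,3E)-penta-1,3-dien-1-yl]-1,2,3,4-tetrahydronaphthalene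
Conditions: 16, KN(SiMe3)2, DME, −60 °C; then 15, −60 °C → rt
Reagents that add atoms: none
Why: Julia–Kocienski olefination: the metalated sulfone adds to the enal, and Smiles rearrangement with loss of sulfur dioxide and tetrazolate forms C15=C16; E is favoured for this sulfone with potassium in DME. A minor Z isomer would be separated here or equilibrated with a trace of I2.

Step 9
Reactants: 18 methyl 3-oxobutanoate
Product: 19 methyl 2-diazo-3-oxobutanoate
Conditions: 4-acetamidobenzenesulfonyl azide, Et3N, MeCN, 0 °C → rt
Reagents that add atoms: 4-acetamidobenzenesulfonyl azide, CC(=O)Nc1ccc(cc1)S(=O)(=O)N=[N+]=[N-]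
Why: Regitz diazo transfer to an active methylene compound.

Step 10
Reactants: 19 methyl 2-diazo-3-oxobutanoate
Product: 20 methyl 2-diazo-3-hydroxybutanoate (racemic)
Conditions: NaBH4, MeOH, 0 °C
Reagents that add atoms: none
Why: Chemoselective borohydride reduction of the ketone; the diazo ester is left intact, and the carbinol centre is removed in the next step.

Step 11
Reactants: 20 methyl 2-diazo-3-hydroxybutanoate
Product: 21 methyl 2-diazobut-3-enoate
Conditions: POCl3, Et3N, CH2Cl2, 0 °C; pentane extract used at once
Reagents that add atoms: none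
Why: Dehydration through the dichlorophosphate and base-induced elimination; 21 is used immediately because it slowly cyclises to a pyrazole on standing.

Step 12
Reactants: 17 (1S,4R)-1-[(1E,3E)-penta-1,3-dien-1-yl]tetralin; 21 methyl 2-diazobut-3-enoate
Product: 23 methyl (4R,7R)-4-Tet-7-methylcyclohepta-1,5-diene-1-carboxylate, via cis-divinylcyclopropane 22 (not isolated)
Conditions: Rh2(DOSP)4 [dirhodium tetrakis(N-(4-dodecylbenzenesulfonyl)prolinate)] (2 mol%) of the handedness that delivers (4R,7R)-23, hexanes, −40 °C → rt; 21 (3 equiv) added over 3 h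
Reagents that add atoms: none
Why: Rh2(DOSP)4 turns 21 into a rhodium vinylcarbene whose carbene carbon (C14) adds across C15=C16, bonding first to the methyl-bearing terminus C15 while charge develops at allylic C16, to give cyclopropane 22 with the vinyl group and the C20=C11 alkenyl group cis. 22 then undergoes a strain-driven [3,3] shift through a boat transition state that makes C11–C12 and breaks C14–C16. The closest known reaction type is the tandem cyclopropanation/Cope rearrangement of vinyldiazoacetates with acyclic dienes, which is documented for (E,E)-1,4-disubstituted dienes but is slow for them. The seven-membered ring is closed in the sigmatropic step, by bond formation between the alkene termini C12 and C11 that are held cis on the cyclopropane. C15 is fixed in the cyclopropanation by the chiral carboxylate ligands. C11 is fixed in the Cope step: the boat geometry with the tetralinyl group of the E alkene pointing outward relates it to C15, so the (E,E)-diene must give the cis (4R,7R) ring. The step needs attack at C15=C16 rather than C11=C20 (which with the same catalyst would give a regioisomeric ester with both new centres inverted, separable as a constitutional isomer) and cyclopropanation rather than insertion into the C1–H bond; the first is secured by the small methyl at C15 against the branched tetralin carbon next to C11, the second by the higher reactivity of a diene and the crowding of the tertiary C1–H.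

Step 13
Reactants: 23 methyl (4R,7R)-4-Tet-7-methylcyclohepta-1,5-diene-1-carboxylate
Product: 24 methyl (2R,5R)-5-Tet-2-methylcyclohept-3-ene-1-carboxylate (both C1 epimers)
Conditions: Cu(OAc)2·H2O (5 mol%), 1,2-bis(diphenylphosphino)benzene (5 mol%), (EtO)2MeSiH, t-BuOH, toluene, rt
Reagents that add atoms: none
Why: Copper-hydride 1,4-reduction: hydride is delivered to C13 of the enoate only and the isolated C16=C20 alkene is inert; the new centre at C14 forms as a mixture, which does not matter because it becomes CH2 in step 15.

Step 14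
Reactants: 24 methyl (2R,5R)-5-Tet-2-methylcyclohept-3-ene-1-carboxylate
Product: 25 (2R,5R)-5-Tet-2-methylcyclohept-3-ene-1-carboxylic acid (both C1 epimers)
Conditions: LiOH·H2O, THF/MeOH/H2O, 50 °C; 1 M HCl
Reagents that add atoms: lithium hydroxide, [Li+].[OH-]
Why: Ester saponification; only C14, which is not retained as a stereocentre, is α to the carboxyl.

Step 15
Reactants: 25 (2R,5R)-5-Tet-2-methylcyclohept-3-ene-1-carboxylic acid
Product: 27 (1S,4R)-5,6-dimethoxy-4-methyl-1-[(1R,4S)-4-methylcyclohept-2-en-1-yl]-1,2,3,4-tetrahydronaphthalene, via thiohydroxamate ester 26 (not isolated)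
Conditions: N-hydroxypyridine-2-thione, DCC, DMAP (cat.), CH2Cl2, rt, dark; then t-BuSH, hν (tungsten lamp), rt
Reagents that add atoms: none
Why: Barton reductive decarboxylation: ester 26 fragments under light to carbon dioxide and the secondary C14 radical, which takes hydrogen from the thiol; no retained stereocentre is touched.

Step 16
Reactants: 27 (1S,4R)-1-[(1R,4S)-4-methylcyclohept-2-en-1-yl]tetralin
Product: 29 (5R,8S)-3,4-dimethoxy-5-methyl-8-[(1R,4S)-4-methylcyclohept-2-en-1-yl]-5,6,7,8-tetrahydronaphthalene-2-carboxylic acid, via aryllithium 28 (not isolated)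
Conditions: n-BuLi, TMEDA, Et2O, 0 °C → rt; CO2, −78 °C → rt; 1 M HCl
Reagents that add atoms: carbon dioxide, O=C=O
Why: Directed ortho-metalation: C7 is the only ring position ortho to a methoxy group, which coordinates lithium, and carboxylation of 28 installs the acid there.

Step 17
Reactants: 29 (5R,8S)-3,4-dimethoxy-5-methyl-8-[(1R,4S)-4-methylcyclohept-2-en-1-yl]-5,6,7,8-tetrahydronaphthalene-2-carboxylic acid
Product: 31 (5R,8S)-8-[(2S,6S)-1,7-dihydroxy-6-methylheptan-2-yl]-3,4-dimethoxy-5-methyl-5,6,7,8-tetrahydronaphthalene-2-carboxylic acid, via ozonide 30 (not isolated)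
Conditions: O3, CH2Cl2, −78 °C (stopped at first persistent blue); then NaBH4, MeOH, −78 → 0 °C
Reagents that add atoms: ozone, [O-][O+]=O
Why: Ozonolysis with reductive work-up: the only alkene is cleaved and the ozonide is reduced directly to the two primary alcohols, so no free α-branched aldehyde persists long enough to epimerise C11 or C15; the carboxyl group makes the arene less prone to attack by ozone.

Step 18
Reactants: 31 (5R,8S)-8-[(2S,6S)-1,7-dihydroxy-6-methylheptan-2-yl]-3,4-dimethoxy-5-methyl-5,6,7,8-tetrahydronaphthalene-2-carboxylic acid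
Product: 32 (5R,8S)-8-[(2S,6S)-1,7-dihydroxy-6-methylheptan-2-yl]-3,4-dihydroxy-5-methyl-5,6,7,8-tetrahydronaphthalene-2-carboxylic acid
Conditions: BBr3 (8 equiv), CH2Cl2, −78 → 0 °C; H2O
Reagents that add atoms: none
Why: Lewis-acid cleavage of both aryl methyl ethers, helped by chelation to the neighbouring carboxyl; the borate esters of the alcohols are hydrolysed on work-up, and the low temperature is chosen to avoid substitution at the primary carbons.

## Compound list

1 | 2,3-dimethoxyphenylboronic acid | COc1cccc(B(O)O)c1OC | starting material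
2 | methyl (E)-but-2-enoate | C/C=C/C(=O)OC | starting material
3 | methyl (3R)-3-(2,3-dimethoxyphenyl)butanoate | C[C@H](CC(=O)OC)c1cccc(OC)c1OC | intermediate
4 | (3R)-3-(2,3-dimethoxyphenyl)butanal | C[C@H](CC=O)c1cccc(OC)c1OC | intermediate
5 | (methoxymethyl)triphenylphosphonium chloride | [Cl-].COC[P+](c1ccccc1)(c1ccccc1)c1ccccc1 | starting material
6 | 1,2-dimethoxy-3-[(2R)-5-methoxypent-4-en-2-yl]benzene (E/Z mixture) | C[C@H](CC=COC)c1cccc(OC)c1OC | intermediate
7 | (4R)-1,5,6-trimethoxy-4-methyl-1,2,3,4-tetrahydronaphthalene (both C1 epimers; not isolated) | COC1CC[C@@H](C)c2c1ccc(OC)c2OC | intermediate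
8 | (1R)-7,8-dimethoxy-1-methyl-1,2-dihydronaphthalene | C1=CC[C@@H](C)c2c1ccc(OC)c2OC | intermediate
9 | 2-[(1R,4R)-5,6-dimethoxy-4-methyl-1,2,3,4-tetrahydronaphthalen-1-yl]-4,4,5,5-tetramethyl-1,3,2-dioxaborolane | CC1(C)OB(OC1(C)C)[C@@H]2CC[C@@H](C)c3c2ccc(OC)c3OC | intermediate
10 | ethenylmagnesium bromide | C=C[Mg]Br | starting material
11 | bromomagnesium ethenyl[(1R,4R)-5,6-dimethoxy-4-methyl-1,2,3,4-tetrahydronaphthalen-1-yl](pinacolato)borate (not isolated) | C=C[B-]1(OC(C)(C)C(C)(C)O1)[C@@H]2CC[C@@H](C)c3c2ccc(OC)c3OC.[Mg+]Br | intermediate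
12 | 2-{2-iodo-1-[(1S,4R)-5,6-dimethoxy-4-methyl-1,2,3,4-tetrahydronaphthalen-1-yl]ethyl}-4,4,5,5-tetramethyl-1,3,2-dioxaborolane (not isolated) | ICC(B1OC(C)(C)C(C)(C)O1)[C@@H]2CC[C@@H](C)c3c2ccc(OC)c3OC | intermediate
13 | (1S,4R)-1-ethenyl-5,6-dimethoxy-4-methyl-1,2,3,4-tetrahydronaphthalene | C=C[C@@H]1CC[C@@H](C)c2c1ccc(OC)c2OC | intermediate
14 | (E)-but-2-enal | C/C=C/C=O | starting material
15 | (2E)-3-[(1S,4R)-5,6-dimethoxy-4-methyl-1,2,3,4-tetrahydronaphthalen-1-yl]prop-2-enal | O=C/C=C/[C@@H]1CC[C@@H](C)c2c1ccc(OC)c2OC | intermediate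
16 | 5-(ethanesulfonyl)-1-phenyl-1H-tetrazole | CCS(=O)(=O)c1nnnn1-c1ccccc1 | starting material
17 | (1S,4R)-5,6-dimethoxy-4-methyl-1-[(1E,3E)-penta-1,3-dien-1-yl]-1,2,3,4-tetrahydronaphthalene | C/C=C/C=C/[C@@H]1CC[C@@H](C)c2c1ccc(OC)c2OC | intermediate
18 | methyl 3-oxobutanoate | CC(=O)CC(=O)OC | starting material
19 | methyl 2-diazo-3-oxobutanoate | CC(=O)C(=[N+]=[N-])C(=O)OC | intermediate
20 | methyl 2-diazo-3-hydroxybutanoate (racemic) | CC(O)C(=[N+]=[N-])C(=O)OC | intermediate
21 | methyl 2-diazobut-3-enoate | C=CC(=[N+]=[N-])C(=O)OC | intermediate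
22 | methyl (1R,2R,3R)-1-ethenyl-2-methyl-3-{(E)-2-[(1S,4R)-5,6-dimethoxy-4-methyl-1,2,3,4-tetrahydronaphthalen-1-yl]ethenyl}cyclopropane-1-carboxylate (alkenyl groups cis, methyl trans to the adjacent alkenyl group; not isolated) | COC(=O)[C@]1(C=C)[C@H](C)[C@H]1/C=C/[C@@H]2CC[C@@H](C)c3c2ccc(OC)c3OC | intermediate
23 | methyl (4R,7R)-4-[(1S,4R)-5,6-dimethoxy-4-methyl-1,2,3,4-tetrahydronaphthalen-1-yl]-7-methylcyclohepta-1,5-diene-1-carboxylate | C[C@@H]1C=C[C@H]([C@@H]2CC[C@@H](C)c3c2ccc(OC)c3OC)CC=C1C(=O)OC | intermediate
24 | methyl (2R,5R)-5-[(1S,4R)-5,6-dimethoxy-4-methyl-1,2,3,4-tetrahydronaphthalen-1-yl]-2-methylcyclohept-3-ene-1-carboxylate (both C1 epimers) | C[C@@H]1C=C[C@H]([C@@H]2CC[C@@H](C)c3c2ccc(OC)c3OC)CCC1C(=O)OC | intermediate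
25 | (2R,5R)-5-[(1S,4R)-5,6-dimethoxy-4-methyl-1,2,3,4-tetrahydronaphthalen-1-yl]-2-methylcyclohept-3-ene-1-carboxylic acid (both C1 epimers) | C[C@@H]1C=C[C@H]([C@@H]2CC[C@@H](C)c3c2ccc(OC)c3OC)CCC1C(=O)O | intermediate
26 | 2-thioxopyridin-1(2H)-yl ester of acid 25 (not isolated) | C[C@@H]1C=C[C@H]([C@@H]2CC[C@@H](C)c3c2ccc(OC)c3OC)CCC1C(=O)ON4C=CC=CC4=S | intermediate
27 | (1S,4R)-5,6-dimethoxy-4-methyl-1-[(1R,4S)-4-methylcyclohept-2-en-1-yl]-1,2,3,4-tetrahydronaphthalene | C[C@@H]1C=C[C@H]([C@@H]2CC[C@@H](C)c3c2ccc(OC)c3OC)CCC1 | intermediate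
28 | C7-lithio derivative of 27, {(5R,8S)-3,4-dimethoxy-5-methyl-8-[(1R,4S)-4-methylcyclohept-2-en-1-yl]-5,6,7,8-tetrahydronaphthalen-2-yl}lithium (not isolated) | C[C@@H]1C=C[C@H]([C@@H]2CC[C@@H](C)c3c2cc([Li])c(OC)c3OC)CCC1 | intermediate
29 | (5R,8S)-3,4-dimethoxy-5-methyl-8-[(1R,4S)-4-methylcyclohept-2-en-1-yl]-5,6,7,8-tetrahydronaphthalene-2-carboxylic acid | C[C@@H]1C=C[C@H]([C@@H]2CC[C@@H](C)c3c2cc(C(=O)O)c(OC)c3OC)CCC1 | intermediate
30 | secondary ozonide of 29 (8,9,10-trioxabicyclo[5.2.1]decane in place of the cycloheptene, C11 and C15 unchanged; not isolated) | C[C@@H]1C4OC(OO4)[C@H]([C@@H]2CC[C@@H](C)c3c2cc(C(=O)O)c(OC)c3OC)CCC1 | intermediate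
31 | (5R,8S)-8-[(2S,6S)-1,7-dihydroxy-6-methylheptan-2-yl]-3,4-dimethoxy-5-methyl-5,6,7,8-tetrahydronaphthalene-2-carboxylic acid | C[C@H](CO)CCC[C@H](CO)[C@@H]1CC[C@@H](C)c2c1cc(C(=O)O)c(OC)c2OC | intermediate
32 | (5R,8S)-8-[(2S,6S)-1,7-dihydroxy-6-methylheptan-2-yl]-3,4-dihydroxy-5-methyl-5,6,7,8-tetrahydronaphthalene-2-carboxylic acid | C[C@H](CO)CCC[C@H](CO)[C@@H]1CC[C@@H](C)c2c1cc(C(=O)O)c(O)c2O | target

## Step count and least certain steps

Total: 18 steps. Longest linear sequence: 15 steps (steps 1–8 and 12–18); steps 9–11 are a three-step side branch to 21.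

**Step 12 (key step).** Carbene transfer to a trans-disubstituted diene terminus is slow. Carbene dimerisation, pyrazole formation from 21 and insertion into the doubly activated C1–H bond may therefore compete. Incomplete discrimination between the two alkenes, or a mismatched facial preference, would erode the C11/C15 configuration. Fallback: an oxyallyl-cation [4+3] cycloaddition, which needs no diazo compound and no sacrificial ester. Diene 17 would be heated with 1,1,3,3-tetrabromoacetone and Fe2(CO)9 in benzene to give the dibromocycloheptenone F1. Reductive debromination (Zn/Cu, NH4Cl, MeOH) would give the cis-3-methyl-6-tetralinylcyclohept-4-enone F2. Its tosylhydrazone F3 would be reduced with catecholborane and then NaOAc, rejoining the route at 27. Facial selectivity would then rest on the C1 stereocentre alone.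

**Step 4.** The electron-rich styrene product can be re-protonated and dimerise or oligomerise under the acid that forms it, and elimination from 7 may stall. Fallback: classical acylation that never exposes the styrene to acid. Enol ether 6 would be hydrolysed (aq. HCl, THF) to (4R)-4-(2,3-dimethoxyphenyl)pentanal F4 and oxidised (NaClO2, NaH2PO4, 2-methylbut-2-ene) to the pentanoic acid F5. Friedel–Crafts cyclisation ((CF3CO)2O, CH2Cl2) would give the 4-methyltetralone F6. This would be converted (KN(SiMe3)2, PhNTf2) into the enol triflate F7 and reduced (Pd(OAc)2, PPh3, HCO2H, n-Bu3N, DMF, 60 °C) to 8.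

**Step 5.** Facial discrimination by the ligand on a cyclic cis-styrene with a remote stereocentre may be insufficient, giving C1 epimers. Fallback: thermodynamic rather than kinetic control of C1, starting from 9 as an epimer mixture. Matteson homologation (ICH2Cl, n-BuLi, THF, −78 °C → rt) would give the homologated boronic ester F8, and oxidation (NaOH, H2O2) the primary alcohol F9. Dess–Martin oxidation would give the tetralin-1-carbaldehyde F10. Equilibration with DBU should enrich the trans isomer, the only one in which both benzylic substituents can sit pseudoaxial, away from the peri methoxy group and the peri hydrogen. Wittig reaction with Ph3P=CHCHO (toluene, 80 °C) would return to 15.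

**Step 16.** Deprotonation at the benzylic methines or allylic positions may compete with ring metalation, or lithiation may be incomplete. Fallback: C–H borylation followed by carboxylation, avoiding strong base. 27 would be borylated ([Ir(OMe)(cod)]2, 4,4'-di-tert-butyl-2,2'-bipyridine, B2pin2, THF, 60 °C) at the less hindered C7 to give the arylboronic ester F11. Carboxylation ((IPr)CuCl, KOt-Bu, CO2, THF, 70 °C; HCl) would return to 29.

**Step 18.** The primary hydroxyls may be converted into bromides, or the second ether cleavage may be incomplete. Fallback: the hydroxyls are masked as esters before the Lewis acid is used. 31 would be acetylated (Ac2O, pyridine, DMAP; aqueous work-up) to the diacetate F12 and demethylated (BBr3, CH2Cl2, −78 → −20 °C) to the catechol diacetate F13. Deacetylation (K2CO3, degassed MeOH) would give 32.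

## Further compounds

F1 | step 12 | 2,7-dibromo-3-methyl-6-[(1S,4R)-5,6-dimethoxy-4-methyl-1,2,3,4-tetrahydronaphthalen-1-yl]cyclohept-4-en-1-one (ring stereocentres as in F2, bromine-bearing carbons as mixtures) | C[C@@H]1C=C[C@H]([C@@H]2CC[C@@H](C)c3c2ccc(OC)c3OC)C(Br)C(=O)C1Br
F2 | step 12 | (3S,6R)-3-methyl-6-[(1S,4R)-5,6-dimethoxy-4-methyl-1,2,3,4-tetrahydronaphthalen-1-yl]cyclohept-4-en-1-one | C[C@@H]1C=C[C@H]([C@@H]2CC[C@@H](C)c3c2ccc(OC)c3OC)CC(=O)C1
F3 | step 12 | 4-methylbenzenesulfonylhydrazone of F2 | C[C@@H]1C=C[C@H]([C@@H]2CC[C@@H](C)c3c2ccc(OC)c3OC)CC(=NNS(=O)(=O)c4ccc(C)cc4)C1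
F4 | step 4 | (4R)-4-(2,3-dimethoxyphenyl)pentanal | C[C@H](CCC=O)c1cccc(OC)c1OC
F5 | step 4 | (4R)-4-(2,3-dimethoxyphenyl)pentanoic acid | C[C@H](CCC(=O)O)c1cccc(OC)c1OC
F6 | step 4 | (4R)-5,6-dimethoxy-4-methyl-3,4-dihydronaphthalen-1(2H)-one | O=C1CC[C@@H](C)c2c1ccc(OC)c2OC
F7 | step 4 | (4R)-5,6-dimethoxy-4-methyl-3,4-dihydronaphthalen-1-yl trifluoromethanesulfonate | O=S(=O)(OC1=CC[C@@H](C)c2c1ccc(OC)c2OC)C(F)(F)F
F8 | step 5 | 2-{[(1R,4R)-5,6-dimethoxy-4-methyl-1,2,3,4-tetrahydronaphthalen-1-yl]methyl}-4,4,5,5-tetramethyl-1,3,2-dioxaborolane | CC1(C)OB(C[C@@H]2CC[C@@H](C)c3c2ccc(OC)c3OC)OC1(C)C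
F9 | step 5 | [(1R,4R)-5,6-dimethoxy-4-methyl-1,2,3,4-tetrahydronaphthalen-1-yl]methanol | OC[C@@H]1CC[C@@H](C)c2c1ccc(OC)c2OC
F10 | step 5 | (1R,4R)-5,6-dimethoxy-4-methyl-1,2,3,4-tetrahydronaphthalene-1-carbaldehyde | O=C[C@@H]1CC[C@@H](C)c2c1ccc(OC)c2OC
F11 | step 16 | 2-{(5R,8S)-3,4-dimethoxy-5-methyl-8-[(1R,4S)-4-methylcyclohept-2-en-1-yl]-5,6,7,8-tetrahydronaphthalen-2-yl}-4,4,5,5-tetramethyl-1,3,2-dioxaborolane | C[C@@H]1C=C[C@H]([C@@H]2CC[C@@H](C)c3c2cc(B4OC(C)(C)C(C)(C)O4)c(OC)c3OC)CCC1
F12 | step 18 | (5R,8S)-8-[(2S,6S)-1,7-diacetoxy-6-methylheptan-2-yl]-3,4-dimethoxy-5-methyl-5,6,7,8-tetrahydronaphthalene-2-carboxylic acid | C[C@H](COC(C)=O)CCC[C@H](COC(C)=O)[C@@H]1CC[C@@H](C)c2c1cc(C(=O)O)c(OC)c2OC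
F13 | step 18 | (5R,8S)-8-[(2S,6S)-1,7-diacetoxy-6-methylheptan-2-yl]-3,4-dihydroxy-5-methyl-5,6,7,8-tetrahydronaphthalene-2-carboxylic acid | C[C@H](COC(C)=O)CCC[C@H](COC(C)=O)[C@@H]1CC[C@@H](C)c2c1cc(C(=O)O)c(O)c2O
A1 | alternative 1 | methyl (5R,8S)-8-[(2S,6S)-1,7-bis(tert-butyldimethylsilyloxy)-6-methylheptan-2-yl]-3,4-dimethoxy-5-methyl-5,6,7,8-tetrahydronaphthalene-2-carboxylate | C[C@H](CO[Si](C)(C)C(C)(C)C)CCC[C@H](CO[Si](C)(C)C(C)(C)C)[C@@H]1CC[C@@H](C)c2c1cc(C(=O)OC)c(OC)c2OC
A2 | alternative 1 | methyl 4,5-dimethoxy-2-oxo-2H-pyran-3-carboxylate bearing at C6 the open chain with the C1 ethynyl group and the bis-silylated C11–C16 unit (stereocentres as in A1) | C[C@H](CO[Si](C)(C)C(C)(C)C)CCC[C@H](CO[Si](C)(C)C(C)(C)C)[C@@H](C#C)CC[C@@H](C)c1oc(=O)c(C(=O)OC)c(OC)c1OC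
A3 | alternative 2 | (2S,4E,6S)-7-(benzyloxy)-6-[(1S,4R)-5,6-dimethoxy-4-methyl-1,2,3,4-tetrahydronaphthalen-1-yl]-2-methylhept-4-en-1-ol | C[C@H](CO)C/C=C/[C@H](COCc1ccccc1)[C@@H]2CC[C@@H](C)c3c2ccc(OC)c3OC
A4 | alternative 2 | 1-[(E)-1-(benzyloxy)-4-iodobut-3-en-2-yl]-5,6-dimethoxy-4-methyl-1,2,3,4-tetrahydronaphthalene with the C1, C4 and C11 configurations of the target | I/C=C/[C@H](COCc1ccccc1)[C@@H]2CC[C@@H](C)c3c2ccc(OC)c3OC
A5 | alternative 2 | prop-2-en-1-ol | C=CCO
A6 | alternative 3 | methyl 2-oxo-4-[(1S,4R)-5,6-dimethoxy-4-methyl-1,2,3,4-tetrahydronaphthalen-1-yl]oxolane-3-carboxylate (C11 as in the target, ester-bearing carbon unspecified) | COC(=O)C1C(=O)OC[C@@H]1[C@@H]2CC[C@@H](C)c3c2ccc(OC)c3OC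
A7 | alternative 3 | methyl 6-[(3R)-3-(2,3-dimethoxyphenyl)butyl]-2-oxo-3-oxabicyclo[3.1.0]hexane-1-carboxylate (chain exo, configuration as in the SMILES) | COC(=O)[C@@]12C(=O)OC[C@@H]1[C@H]2CC[C@@H](C)c3cccc(OC)c3OC
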